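**Retrosynthetic overview**
1. The C7 carbinol comes from a C7 ketone plus a methyl nucleophile. The C6–CH2 bond is cut by an aldol between the C6 (α′) enolate of a bicyclic enone (rings A and B) and a β,γ-unsaturated aldehyde carrying ring C. Dehydration and conjugate reduction then leave the CH2CH2 linker.
2. Rings A (oxepane) and B (cyclohexanone) are formed in that order in one epoxonium cascade of a Shi-derived diepoxy enol silane made from (E)-geranylacetone.
3. Ring C is bought as 2-methylcyclohexane-1,3-dione. A desymmetrizing CBS reduction sets both stereocentres, cross-metathesis builds the side chain, and enol triflate, Stille coupling and hydroboration give the ring alkene and the two-carbon aldehyde.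
4. No ring is formed after the coupling.

**Assumptions.** Benzoxepine atoms are numbered O1, C2–C5, C5a, C6–C9, C9a. The D-fructose-derived Shi ketone is taken to give (R)-configured epoxide carbons, and the (S)-CBS catalyst the (R)-carbinol. CyR = (5R,6S)-2,6-dimethyl-6-[(2E)-4-methyl-4-(triethylsilyloxy)pent-2-en-1-yl]-5-(triethylsilyloxy)cyclohex-1-en-1-yl (OSiEt3 cis to the pentenyl chain).

## Fragment 1 (rings A and B)

Step 1
Reactants: 1 geranyl bromide; 2 ethyl acetoacetate
Product: 3 ethyl (4E)-2-acetyl-5,9-dimethyldeca-4,8-dienoate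
Conditions: K2CO3, acetone, 56 °C
Reagents that add atoms: none
Why: Acetoacetic ester alkylation of the doubly activated methylene with a primary allylic bromide is a clean SN2 reaction, and the racemic α-centre becomes CH2 in step 2.

Step 2
Reactants: 3 alkylated acetoacetate
Product: 5 (5E)-6,10-dimethylundeca-5,9-dien-2-one (geranylacetone), via β-keto acid 4 (not isolated)
Conditions: KOH, MeOH–H2O, 60 °C; then 2 M HCl, 60 °C
Reagents that add atoms: none
Why: Saponification and decarboxylation of the β-keto acid (ketonic cleavage) leave the (E)-alkene untouched and create no stereocentre.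

Step 3
Reactants: 5 geranylacetone
Product: 6 (R,R,R)-diepoxy ketone
Conditions: 1,2:4,5-di-O-isopropylidene-β-D-erythro-2,3-hexodiulo-2,6-pyranose (Shi ketone, 0.4 equiv), KHSO5 (as 2KHSO5·KHSO4·K2SO4), K2CO3, Bu4NHSO4, MeCN–CH2(OMe)2–aq. Na2B4O7, 0 °C
Reagents that add atoms: potassium peroxymonosulfate, [K+].[O-]S(=O)(=O)OO
Why: Shi asymmetric epoxidation attacks both trisubstituted alkenes through the same spiro transition state, which sets all three epoxide stereocentres as R (they become C9a, C5a and C3), while the ketone is inert at pH 10.5.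

Step 4
Reactants: 6 diepoxy ketone
Product: 7 terminal trimethylsilyl enol ether of 6
Conditions: LiN(iPr)2, Me3SiCl, THF, −78 °C (in situ quench); non-aqueous work-up
Reagents that add atoms: chlorotrimethylsilane, C[Si](C)(C)Cl
Why: Kinetic enolization of a methyl ketone occurs on the CH3 side and is trapped at once as the enol silane, and trisubstituted epoxides tolerate the amide base at −78 °C.

Step 5
Reactants: 7 diepoxy enol silane
Product: 9 (3R,5aR,9aR)-3-hydroxy-2,2,5a-trimethyloctahydro-1-benzoxepin-7(2H)-one, via trimethylsilyl ether 8 (not isolated)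
Conditions: Me3SiOTf (0.3 equiv), 2,6-di-tert-butyl-4-methylpyridine, CH2Cl2, −78 °C; then K2CO3 (cat.), MeOH, 0 °C
Reagents that add atoms: none
Why: In this epoxonium cascade (tandem oxa- and carbacyclization) the silyl-activated terminal epoxide is opened at its tertiary carbon by the internal epoxide oxygen to close ring A, and the enol silane then opens the epoxonium at its tertiary carbon with inversion to close ring B, so the (E)-derived (R,R) epoxide gives the trans ring fusion (5aR,9aR) and the terminal epoxide gives 3R with retention.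

Step 6
Reactants: 9 hydroxy ketone
Product: 10 triethylsilyl ether of 9
Conditions: Et3SiCl, imidazole, DMF, 23 °C
Reagents that add atoms: chlorotriethylsilane, CC[Si](CC)(CC)Cl
Why: Standard silylation of the only hydroxyl gives a group that survives strong base and is removed by fluoride at the end.

Step 7
Reactants: 10 silyl-protected ketone
Product: 12 (3R,5aR,9aR)-2,2,5a-trimethyl-3-(triethylsilyloxy)-2,3,4,5,5a,9a-hexahydro-1-benzoxepin-7(6H)-one, via silyl enol ether 11 (not isolated)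
Conditions: LiN(iPr)2, Me3SiCl, THF, −78 °C; then Pd(OAc)2 (1.1 equiv), MeCN, 23 °C
Reagents that add atoms: none
Why: In this Saegusa–Ito oxidation, kinetic enolization occurs at the unhindered C8, and because C5a is quaternary only the C8–C9 side can undergo β-hydride elimination, so a single enone forms.

## Fragment 2 (ring C)

Step 8
Reactants: 13 2-methylcyclohexane-1,3-dione; 14 allyl bromide
Product: 15 2-methyl-2-(prop-2-en-1-yl)cyclohexane-1,3-dione
Conditions: 1 M aq. NaOH, 23 °C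
Reagents that add atoms: none
Why: C-alkylation of the stabilized 1,3-dione enolate with a reactive allylic halide in water builds the quaternary carbon as an achiral, prochiral centre.

Step 9
Reactants: 15 allyl methyl dione
Product: 16 (2R,3R)-3-hydroxy-2-methyl-2-(prop-2-en-1-yl)cyclohexan-1-one
Conditions: (S)-1-methyl-3,3-diphenyltetrahydro-1H,3H-pyrrolo[1,2-c][1,3,2]oxazaborole ((S)-2-methyl-CBS-oxazaborolidine, 0.2 equiv), catecholborane, toluene, −60 °C; then MeOH, aq. NaOH wash
Reagents that add atoms: none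
Why: This CBS reduction desymmetrizes the dione, because the (S)-catalyst gives the (R)-carbinol with the quaternary carbon as the large group and hydride delivery from the methyl face (anti to allyl) selects the carbonyl that places OH cis to allyl, so both centres are set as (2R,3R).

Step 10
Reactants: 16 hydroxy ketone; 17 2-methylbut-3-en-2-ol
Product: 18 (2R,3R)-3-hydroxy-2-[(2E)-4-hydroxy-4-methylpent-2-en-1-yl]-2-methylcyclohexan-1-one
Conditions: 17 (8 equiv), second-generation Grubbs catalyst (H2IMes)(PCy3)Cl2Ru=CHPh (5 mol %), CH2Cl2, 40 °C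
Reagents that add atoms: none
Why: Olefin cross-metathesis of a terminal alkene with an excess of a hindered tertiary allylic alcohol gives the (E)-alkene selectively and loses only ethene.

Step 11
Reactants: 18 diol
Product: 19 bis(triethylsilyl) ether of 18
Conditions: Et3SiOTf, 2,6-lutidine, CH2Cl2, −78 → 0 °C
Reagents that add atoms: triethylsilyl trifluoromethanesulfonate, CC[Si](CC)(CC)OS(=O)(=O)C(F)(F)F
Why: The silyl triflate is reactive enough to silylate the tertiary allylic alcohol as well as the secondary one, and the hindered base leaves the ketone alone.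

Step 12
Reactants: 19 protected ketone
Product: 21 (2R,3R,6RS)-2,6-dimethyl ketone, via lithium enolate 20 (not isolated)
Conditions: LiN(iPr)2, THF, −78 °C; then MeI, −78 → −20 °C
Reagents that add atoms: iodomethane, CI
Why: The ketone can enolize only toward C6 because C2 is quaternary, so this enolate alkylation is regiospecific, and the new C6 centre (a mixture) becomes sp2 in step 13.

Step 13
Reactants: 21 dimethyl ketone
Product: 23 (5R,6R)-enol triflate, via potassium enolate 22 (not isolated)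
Conditions: KN(SiMe3)2, THF, −78 → 0 °C; then PhNTf2, −78 → 23 °C
Reagents that add atoms: N-phenylbis(trifluoromethanesulfonimide), O=S(=O)(N(c1ccccc1)S(=O)(=O)C(F)(F)F)C(F)(F)F
Why: Deprotonation is again possible only at C6, so O-triflation of the fully substituted enolate fixes the ring double bond between the former carbonyl carbon and the methyl-bearing carbon.

Step 14
Reactants: 23 enol triflate
Product: 24 (5R,6S)-1-ethenyl diene
Conditions: tributyl(vinyl)stannane, Pd(PPh3)4 (5 mol %), LiCl, THF, 65 °C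
Reagents that add atoms: tributyl(vinyl)stannane, C=C[Sn](CCCC)(CCCC)CCCC
Why: Stille coupling of a cyclohexenyl triflate with a vinylstannane, promoted by LiCl, tolerates the hindered position and touches no stereocentre.

Step 15
Reactants: 24 diene
Product: 26 2-(CyR)ethan-1-ol, via alkylborane 25 (not isolated)
Conditions: 9-BBN, THF, 0 → 23 °C; then aq. NaOH, H2O2, 0 °C
Reagents that add atoms: hydrogen peroxide, OO
Why: In this hydroboration–oxidation, 9-BBN adds anti-Markovnikov to the monosubstituted vinyl group far faster than to the tetrasubstituted ring alkene or the hindered internal (E)-alkene.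

Step 16
Reactants: 26 homoallylic alcohol
Product: 27 2-(CyR)acetaldehyde
Conditions: Dess–Martin periodinane, NaHCO3, CH2Cl2, 0 °C (used at once)
Reagents that add atoms: none
Why: Buffered Dess–Martin oxidation gives the β,γ-unsaturated aldehyde without acid or base that could move the tetrasubstituted alkene into conjugation.

## Coupling and completion

Step 17
Reactants: 12 bicyclic enone; 27 aldehyde
Product: 29 β-hydroxy enone (mixture at C6 and at the carbinol carbon), via lithium dienolate 28 (not isolated)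
Conditions: LiN(iPr)2, THF, −78 °C (12 added to the base); then 27, −78 °C, 15 min; AcOH quench at −78 °C
Reagents that add atoms: none
Why: In this directed aldol addition the base removes the only kinetically accessible α-proton of the enone (C6, since C8 is vinylic), and the cross-conjugated lithium dienolate adds to the unhindered aldehyde faster than it deprotonates it; the two new centres are erased in steps 18 and 19.

Step 18
Reactants: 29 aldol adduct
Product: 31 cross-conjugated dienone with an exocyclic C6 alkylidene, via mesylate 30 (not isolated)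
Conditions: MsCl, Et3N, CH2Cl2, 0 °C; then DBU, 0 → 23 °C
Reagents that add atoms: none
Why: Mesylation followed by E1cB elimination through the C6 enolate removes the only acidic β-hydrogen, so the alkene forms toward C6 and not toward the allylic CH2.

Step 19
Reactants: 31 dienone
Product: 32 (3R,5aR,6R,9aR)-6-[2-(CyR)ethyl] saturated ketone
Conditions: [(Ph3P)CuH]6 (0.8 equiv of hexamer), H2O, benzene–THF, 23 °C
Reagents that add atoms: none
Why: Copper hydride conjugate reduction takes both enone units and spares isolated alkenes, and water protonates the C6 enolate from the face opposite the axial C5a methyl, which puts the side chain equatorial (6R).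

Step 20
Reactants: 32 ketone
Product: 33 tris(triethylsilyl) ether of the target
Conditions: MeLi, CeCl3, THF, −78 °C; aq. NH4Cl
Reagents that add atoms: methyllithium, [Li]C
Why: In this organocerium 1,2-addition the non-basic methyl reagent attacks from the equatorial direction because the axial path is blocked by the syn-axial C5a methyl, which gives the axial hydroxyl and equatorial methyl (7S).

Step 21
Reactants: 33 tris-silyl ether
Product: 34 target
Conditions: Bu4NF, THF, 23 → 45 °C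
Reagents that add atoms: none
Why: Fluoride-driven desilylation removes all three triethylsilyl ethers under basic conditions that do not ionize the tertiary or allylic alcohols.

## Compound list

1 | geranyl bromide, (2E)-1-bromo-3,7-dimethylocta-2,6-diene | CC(C)=CCC/C(C)=C/CBr | starting material
2 | ethyl acetoacetate | CCOC(=O)CC(C)=O | starting material
3 | ethyl (4E)-2-acetyl-5,9-dimethyldeca-4,8-dienoate (racemic) | CCOC(=O)C(C/C=C(\C)CCC=C(C)C)C(C)=O | intermediate
4 | (4E)-2-acetyl-5,9-dimethyldeca-4,8-dienoic acid | OC(=O)C(C/C=C(\C)CCC=C(C)C)C(C)=O | intermediate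
5 | (5E)-6,10-dimethylundeca-5,9-dien-2-one | CC(=O)CC/C=C(\C)CCC=C(C)C | intermediate
6 | 4-[(2R,3R)-3-{2-[(2R)-3,3-dimethyloxiran-2-yl]ethyl}-3-methyloxiran-2-yl]butan-2-one | CC(=O)CC[C@H]1O[C@]1(C)CC[C@H]1OC1(C)C | intermediate
7 | trimethyl({4-[(2R,3R)-3-{2-[(2R)-3,3-dimethyloxiran-2-yl]ethyl}-3-methyloxiran-2-yl]but-1-en-2-yl}oxy)silane | C=C(O[Si](C)(C)C)CC[C@H]1O[C@]1(C)CC[C@H]1OC1(C)C | intermediate
8 | (3R,5aR,9aR)-2,2,5a-trimethyl-3-(trimethylsilyloxy)octahydro-1-benzoxepin-7(2H)-one | O=C1C[C@@]2(C)CC[C@@H](O[Si](C)(C)C)C(C)(C)O[C@@H]2CC1 | intermediate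
9 | (3R,5aR,9aR)-3-hydroxy-2,2,5a-trimethyloctahydro-1-benzoxepin-7(2H)-one (trans-fused) | O=C1C[C@@]2(C)CC[C@@H](O)C(C)(C)O[C@@H]2CC1 | intermediate
10 | (3R,5aR,9aR)-2,2,5a-trimethyl-3-(triethylsilyloxy)octahydro-1-benzoxepin-7(2H)-one | O=C1C[C@@]2(C)CC[C@@H](O[Si](CC)(CC)CC)C(C)(C)O[C@@H]2CC1 | intermediate
11 | (3R,5aR,9aR)-2,2,5a-trimethyl-3-(triethylsilyloxy)-7-(trimethylsilyloxy)-2,3,4,5,5a,6,9,9a-octahydro-1-benzoxepine | C[Si](C)(C)OC=1C[C@@]2(C)CC[C@@H](O[Si](CC)(CC)CC)C(C)(C)O[C@@H]2CC=1 | intermediate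
12 | (3R,5aR,9aR)-2,2,5a-trimethyl-3-(triethylsilyloxy)-2,3,4,5,5a,9a-hexahydro-1-benzoxepin-7(6H)-one | O=C1C[C@@]2(C)CC[C@@H](O[Si](CC)(CC)CC)C(C)(C)O[C@@H]2C=C1 | intermediate
13 | 2-methylcyclohexane-1,3-dione | CC1C(=O)CCCC1=O | starting material
14 | allyl bromide | C=CCBr | starting material
15 | 2-methyl-2-(prop-2-en-1-yl)cyclohexane-1,3-dione | C=CCC1(C)C(=O)CCCC1=O | intermediate
16 | (2R,3R)-3-hydroxy-2-methyl-2-(prop-2-en-1-yl)cyclohexan-1-one (OH cis to allyl) | O=C1[C@](C)(CC=C)[C@H](O)CCC1 | intermediate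
17 | 2-methylbut-3-en-2-ol | C=CC(C)(C)O | starting material
18 | (2R,3R)-3-hydroxy-2-[(2E)-4-hydroxy-4-methylpent-2-en-1-yl]-2-methylcyclohexan-1-one | O=C1[C@](C)(C/C=C/C(C)(C)O)[C@H](O)CCC1 | intermediate
19 | (2R,3R)-2-methyl-2-[(2E)-4-methyl-4-(triethylsilyloxy)pent-2-en-1-yl]-3-(triethylsilyloxy)cyclohexan-1-one | O=C1[C@](C)(C/C=C/C(C)(C)O[Si](CC)(CC)CC)[C@H](O[Si](CC)(CC)CC)CCC1 | intermediate
20 | lithium (5R,6R)-6-methyl-6-[(2E)-4-methyl-4-(triethylsilyloxy)pent-2-en-1-yl]-5-(triethylsilyloxy)cyclohex-1-en-1-olate | [Li]OC=1[C@](C)(C/C=C/C(C)(C)O[Si](CC)(CC)CC)[C@H](O[Si](CC)(CC)CC)CCC=1 | intermediate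
21 | (2R,3R,6RS)-2,6-dimethyl-2-[(2E)-4-methyl-4-(triethylsilyloxy)pent-2-en-1-yl]-3-(triethylsilyloxy)cyclohexan-1-one | O=C1[C@](C)(C/C=C/C(C)(C)O[Si](CC)(CC)CC)[C@H](O[Si](CC)(CC)CC)CCC1C | intermediate
22 | potassium (5R,6R)-2,6-dimethyl-6-[(2E)-4-methyl-4-(triethylsilyloxy)pent-2-en-1-yl]-5-(triethylsilyloxy)cyclohex-1-en-1-olate | [K]OC=1[C@](C)(C/C=C/C(C)(C)O[Si](CC)(CC)CC)[C@H](O[Si](CC)(CC)CC)CCC=1C | intermediate
23 | (5R,6R)-2,6-dimethyl-6-[(2E)-4-methyl-4-(triethylsilyloxy)pent-2-en-1-yl]-5-(triethylsilyloxy)cyclohex-1-en-1-yl trifluoromethanesulfonate | CC1=C(OS(=O)(=O)C(F)(F)F)[C@](C)(C/C=C/C(C)(C)O[Si](CC)(CC)CC)[C@H](O[Si](CC)(CC)CC)CC1 | intermediate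
24 | (5R,6S)-1-ethenyl-2,6-dimethyl-6-[(2E)-4-methyl-4-(triethylsilyloxy)pent-2-en-1-yl]-5-(triethylsilyloxy)cyclohex-1-ene | CC1=C(C=C)[C@](C)(C/C=C/C(C)(C)O[Si](CC)(CC)CC)[C@H](O[Si](CC)(CC)CC)CC1 | intermediate
25 | 9-[2-(CyR)ethyl]-9-borabicyclo[3.3.1]nonane | CC1=C(CCB2C3CCCC2CCC3)[C@](C)(C/C=C/C(C)(C)O[Si](CC)(CC)CC)[C@H](O[Si](CC)(CC)CC)CC1 | intermediate
26 | 2-(CyR)ethan-1-ol | CC1=C(CCO)[C@](C)(C/C=C/C(C)(C)O[Si](CC)(CC)CC)[C@H](O[Si](CC)(CC)CC)CC1 | intermediate
27 | 2-(CyR)acetaldehyde | CC1=C(CC=O)[C@](C)(C/C=C/C(C)(C)O[Si](CC)(CC)CC)[C@H](O[Si](CC)(CC)CC)CC1 | intermediate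
28 | lithium (3R,5aR,9aR)-2,2,5a-trimethyl-3-(triethylsilyloxy)-2,3,4,5,5a,9a-hexahydro-1-benzoxepin-7-olate | [Li]OC1=C[C@@]2(C)CC[C@@H](O[Si](CC)(CC)CC)C(C)(C)O[C@@H]2C=C1 | intermediate
29 | (3R,5aR,9aR)-6-[1-hydroxy-2-(CyR)ethyl]-2,2,5a-trimethyl-3-(triethylsilyloxy)-2,3,4,5,5a,9a-hexahydro-1-benzoxepin-7(6H)-one (mixture at C6 and carbinol) | CC1=C(CC(O)C2[C@@]3(C)CC[C@@H](O[Si](CC)(CC)CC)C(C)(C)O[C@@H]3C=CC2=O)[C@](C)(C/C=C/C(C)(C)O[Si](CC)(CC)CC)[C@H](O[Si](CC)(CC)CC)CC1 | intermediate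
30 | methanesulfonate of 29 | CC1=C(CC(OS(C)(=O)=O)C2[C@@]3(C)CC[C@@H](O[Si](CC)(CC)CC)C(C)(C)O[C@@H]3C=CC2=O)[C@](C)(C/C=C/C(C)(C)O[Si](CC)(CC)CC)[C@H](O[Si](CC)(CC)CC)CC1 | intermediate
31 | (3R,5aR,9aR)-6-[2-(CyR)ethylidene]-2,2,5a-trimethyl-3-(triethylsilyloxy)-2,3,4,5,5a,9a-hexahydro-1-benzoxepin-7(6H)-one (exocyclic alkene geometry not defined) | CC1=C(CC=C2[C@@]3(C)CC[C@@H](O[Si](CC)(CC)CC)C(C)(C)O[C@@H]3C=CC2=O)[C@](C)(C/C=C/C(C)(C)O[Si](CC)(CC)CC)[C@H](O[Si](CC)(CC)CC)CC1 | intermediate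
32 | (3R,5aR,6R,9aR)-6-[2-(CyR)ethyl]-2,2,5a-trimethyl-3-(triethylsilyloxy)octahydro-1-benzoxepin-7(2H)-one | CC1=C(CC[C@@H]2[C@@]3(C)CC[C@@H](O[Si](CC)(CC)CC)C(C)(C)O[C@@H]3CCC2=O)[C@](C)(C/C=C/C(C)(C)O[Si](CC)(CC)CC)[C@H](O[Si](CC)(CC)CC)CC1 | intermediate
33 | (3R,5aR,6R,7S,9aR)-6-[2-(CyR)ethyl]-2,2,5a,7-tetramethyl-3-(triethylsilyloxy)decahydro-1-benzoxepin-7-ol | CC1=C(CC[C@@H]2[C@@]3(C)CC[C@@H](O[Si](CC)(CC)CC)C(C)(C)O[C@@H]3CC[C@]2(C)O)[C@](C)(C/C=C/C(C)(C)O[Si](CC)(CC)CC)[C@H](O[Si](CC)(CC)CC)CC1 | intermediate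
34 | (3R,5aR,6R,7S,9aR)-6-{2-[(5R,6S)-5-hydroxy-6-[(2E)-4-hydroxy-4-methylpent-2-en-1-yl]-2,6-dimethylcyclohex-1-en-1-yl]ethyl}-2,2,5a,7-tetramethyldecahydro-1-benzoxepine-3,7-diol | CC1=C(CC[C@@H]2[C@@]3(C)CC[C@@H](O)C(C)(C)O[C@@H]3CC[C@]2(C)O)[C@](C)(C/C=C/C(C)(C)O)[C@H](O)CC1 | target

## Step count and risks

Total steps: 21. Longest linear sequence: 14 steps (steps 8–16, then 17–21, from 2-methylcyclohexane-1,3-dione). The other branch is 12 steps (steps 1–7, then 17–21).

**Step 5 (epoxonium cascade).** The enol silane may be too weak or too labile a terminator and give partly cyclized material. The fallback sets out from 6. Its kinetic enolate (LiN(iPr)2, PhNTf2, THF, −78 °C) is trapped as the enol triflate F1. Coupling with Me3SiCH2MgCl under Pd(PPh3)4 catalysis gives the 2-substituted allylsilane F2, a stable and more nucleophilic terminator. The same cascade (Me3SiOTf cat., 2,6-di-tert-butyl-4-methylpyridine, CH2Cl2, −78 °C) then gives the 7-methylidene bicycle as its trimethylsilyl ether F3. Ozonolysis (O3, CH2Cl2, −78 °C; Me2S) comes back to the route at 8, which is methanolysed to 9 as before.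

**Step 17 (aldol).** The lithium dienolate may deprotonate the β,γ-unsaturated aldehyde instead of adding to it. The fallback sets out from 12. The enone is converted (LiN(iPr)2, Me3SiCl, THF, −78 °C) into the isolated 7-trimethylsilyloxy diene F4. This is joined to 27 in a Mukaiyama aldol addition (BF3·OEt2, CH2Cl2, −78 °C), with no basic species present, and comes back to the route at 29 after aqueous work-up.

**Step 18 (dehydration).** Base may move the new exocyclic alkene, which is skipped to the ring C alkene, out of conjugation, or the C6 hydrogen may be poorly aligned for elimination. The fallback sets out from 29 and avoids any alkene at C6. Acylation with PhOC(S)Cl and pyridine gives the O-phenyl thionocarbonate F5. Barton–McCombie reduction (Bu3SnH, AIBN, toluene, 80 °C) gives the 6-alkyl enone F6 as a C6 mixture. LiN(iPr)2 at −78 °C gives the lithium dienolate F7, and kinetic protonation with 2,6-di-tert-butyl-4-methylphenol from the face opposite the C5a methyl gives the (6R)-enone F8. Conjugate reduction of the ring alkene with [(Ph3P)CuH]6 and water comes back to the route at 32.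

## Further compounds

F1 | step 5 | 4-[(2R,3R)-3-{2-[(2R)-3,3-dimethyloxiran-2-yl]ethyl}-3-methyloxiran-2-yl]but-1-en-2-yl trifluoromethanesulfonate | C=C(OS(=O)(=O)C(F)(F)F)CC[C@H]1O[C@]1(C)CC[C@H]1OC1(C)C
F2 | step 5 | trimethyl{2-methylidene-4-[(2R,3R)-3-{2-[(2R)-3,3-dimethyloxiran-2-yl]ethyl}-3-methyloxiran-2-yl]butyl}silane | C=C(C[Si](C)(C)C)CC[C@H]1O[C@]1(C)CC[C@H]1OC1(C)C
F3 | step 5 | trimethyl{[(3R,5aR,9aR)-2,2,5a-trimethyl-7-methylidenedecahydro-1-benzoxepin-3-yl]oxy}silane | C=C1C[C@@]2(C)CC[C@@H](O[Si](C)(C)C)C(C)(C)O[C@@H]2CC1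
F4 | step 17 | (3R,5aR,9aR)-2,2,5a-trimethyl-3-(triethylsilyloxy)-7-(trimethylsilyloxy)-2,3,4,5,5a,9a-hexahydro-1-benzoxepine | C[Si](C)(C)OC1=C[C@@]2(C)CC[C@@H](O[Si](CC)(CC)CC)C(C)(C)O[C@@H]2C=C1
F5 | step 18 | O-phenyl thionocarbonate of 29 | CC1=C(CC(OC(=S)Oc4ccccc4)C2[C@@]3(C)CC[C@@H](O[Si](CC)(CC)CC)C(C)(C)O[C@@H]3C=CC2=O)[C@](C)(C/C=C/C(C)(C)O[Si](CC)(CC)CC)[C@H](O[Si](CC)(CC)CC)CC1
F6 | step 18 | (3R,5aR,9aR)-6-[2-(CyR)ethyl]-2,2,5a-trimethyl-3-(triethylsilyloxy)-2,3,4,5,5a,9a-hexahydro-1-benzoxepin-7(6H)-one (C6 mixture) | CC1=C(CCC2[C@@]3(C)CC[C@@H](O[Si](CC)(CC)CC)C(C)(C)O[C@@H]3C=CC2=O)[C@](C)(C/C=C/C(C)(C)O[Si](CC)(CC)CC)[C@H](O[Si](CC)(CC)CC)CC1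
F7 | step 18 | lithium dienolate of F6 | CC1=C(CCC=2[C@@]3(C)CC[C@@H](O[Si](CC)(CC)CC)C(C)(C)O[C@@H]3C=CC=2O[Li])[C@](C)(C/C=C/C(C)(C)O[Si](CC)(CC)CC)[C@H](O[Si](CC)(CC)CC)CC1
F8 | step 18 | (3R,5aR,6R,9aR)-6-[2-(CyR)ethyl]-2,2,5a-trimethyl-3-(triethylsilyloxy)-2,3,4,5,5a,9a-hexahydro-1-benzoxepin-7(6H)-one | CC1=C(CC[C@@H]2[C@@]3(C)CC[C@@H](O[Si](CC)(CC)CC)C(C)(C)O[C@@H]3C=CC2=O)[C@](C)(C/C=C/C(C)(C)O[Si](CC)(CC)CC)[C@H](O[Si](CC)(CC)CC)CC1
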